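- The unit I reckoned in was the yield per Z: the level of J, the monomer X built into chains started by Z, divided by the Z charged.

in all of them: X 0.80 M

|  | Z | remark | time |
|---|---|---|---|
| zeta | 7.2 mM | run made earlier |  |
| theta | 14 mM | run made earlier |  |
| teal | 20 mM |  | 5.0 d |
| blue | 12 mM |  | 5.0 d |

| run | time / d | J / % | X / % |
|---|---|---|---|
| zeta | 0.625 | 38 | 63 |
| zeta | 1.25 | 39 | 62 |
| zeta | 1.67 | 39 | 60 |
| zeta | 2.50 | 37 | 58 |
| zeta | 3.00 | 39 | 64 |
| zeta | 4.00 | 39 | 57 |
| theta | 0.625 | 56 | 44 |
| theta | 1.25 | 63 | 36 |
| theta | 1.67 | 65 | 37 |
| theta | 2.50 | 65 | 36 |
| theta | 3.00 | 66 | 35 |
| theta | 4.00 | 67 | 32 |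

(scatter of a reading: 1.5 percentage points)

- which of the two ends with the longer chains by the average number of monomer units in a chain (chains begun, living or dead) ("neither" if they lie within 10 %) (teal / blue / neither)
- average number of monomer units in a chain (chains begun, living or dead) at the end, teal
- average number of monomer units in a chain (chains begun, living or dead) at the end, blue

- the average divides the monomer in chains by the number of chains begun, living and dead together
- the earlier runs do not show the number of chains; that part of a forecast is a guess

- Averaging the readings from 1.67 d on, I read 42.8 per Z in zeta, more than the 37.6 in theta.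
- I turned the question round: for blue to beat teal beyond the margin of 10 %, the length per chain would have to fall by more than that margin between 12 mM and 20 mM of Z.
- If each Z began one chain, yield would equal length, and the straight line through both readings would give 39.1 in blue and 33.0 in teal, a ratio beyond the margin.
- But the yield would also fall if some Z were lost without starting a chain, so I treated that loss as a correction growing with [Z].
- Running the line back to no loss gave a reading of 48.3, the units one chain gathers before it dies, or kinetic chain length.
- At 0.625 d, zeta had a larger share of its later J than theta, so these readings showed no sooner stop at the higher [Z], and I kept one length.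
- My reckoning therefore said neither, with about 48.3 in both flasks and 19.0 % of Z lost in blue and 31.7 % in teal; the number of chains stayed a guess.
- The forecast differed: blue, with 32 in teal and 40 in blue, “Assuming each Z begins one chain”.

    X + Z → D + J (k = 0.401 /M/h)
    2 Z → G (k = 12.1 /M/h)
    D + X → E (k = 0.551 /M/h)
    X + D → J + D, rate k4*[D]*[X] (k = 30.4 /M/h)

- The simulation gave neither, with 56.2 in teal and 56.2 in blue. Two Z go into each G, and at the end G held 42.3 % of the Z charged in teal and 30.7 % in blue. The neighbouring flask is blue with [Z] at 0.0048 M. My line gives it a yield of 44.6 per Z, below 48.3, and so J of 26.8 %. It ended with J at 28.6 % and chains of 56.2.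

(The data were computed from invented constants, and the scatter is random.)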